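The route rests on breaking the C3a–C8a bond of the five-membered ring. Counted round that ring, C3a and the quaternary, methyl-bearing C8a are bridged by C3, C2 and C1. The other two neighbours of C3a (C3 and C4) both carry oxygen, so read backwards the ring is a cyclopentanone with an ester on its α-carbon. A carbene held by Rh2(OAc)4 at C3a can therefore insert into a tertiary C8a–H bond. One operation gives the carbocycle, the C3a–C8a bond and the quaternary stereocentre, with retention. The precursor is an acyclic α-diazo-β-keto ester whose only stereocentre is bought as methyl (R)-3-hydroxy-2-methylpropanoate. The seven-membered ring is closed late by metathesis at C6=C7.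

Key step: step 6

Remarks on the chemistry:
- The target SMILES reads as (3R,3aS,4R,8aS). The rings are trans-fused. The C8a methyl, the C3 hydroxyl and the C4 acyloxy group lie on one face; H-3a and the isopropyl group lie on the other. The route is planned for exactly this isomer.
- Azulene numbering of the target is used for all intermediates. In the hydroxy ester, CH2OH becomes C8 and CO2Me becomes C1, so the R building block maps onto 8aS when the insertion goes with retention.
- Assumption: the two C8 carbinol epimers formed in step 15 are carried together, because C8 becomes a ketone in step 17.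

Step 1
Reactants: 1 methyl (R)-3-hydroxy-2-methylpropanoate
Product: 2 methyl (R)-3-(tert-butyldiphenylsilyloxy)-2-methylpropanoate
Conditions: TBDPSCl, imidazole, DMF, rt
Reagents that add atoms: tert-butyldiphenylsilyl chloride, CC(C)(C)[Si](Cl)(c1ccccc1)c1ccccc1
Why: Routine imidazole-promoted O-silylation of a primary alcohol leaves the stereocentre untouched and installs a bulky, only weakly electron-withdrawing ether that is inert to carbenes, hydrides and Grignard reagents.

Step 2
Reactants: 2 methyl (R)-3-(tert-butyldiphenylsilyloxy)-2-methylpropanoate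
Product: 3 (S)-3-(tert-butyldiphenylsilyloxy)-2-methylpropan-1-ol
Conditions: i-Bu2AlH (2.5 equiv), CH2Cl2, −78 → 0 °C
Reagents that add atoms: none
Why: Hydride reduction takes the ester straight to the primary alcohol, so no epimerisable aldehyde is handled and the stereocentre is preserved (S only through a change of CIP priorities).

Step 3
Reactants: 3 (S)-3-(tert-butyldiphenylsilyloxy)-2-methylpropan-1-ol
Product: 4 (R)-tert-butyl(3-iodo-2-methylpropoxy)diphenylsilane
Conditions: I2, PPh3, imidazole, CH2Cl2, 0 °C → rt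
Reagents that add atoms: iodine, II
Why: Appel-type (Garegg–Samuelsson) iodination runs by SN2 displacement of the oxyphosphonium group at the primary carbon and does not touch the neighbouring stereocentre.

Step 4
Reactants: 4 (R)-tert-butyl(3-iodo-2-methylpropoxy)diphenylsilane; 5 methyl acetoacetate
Product: 7 methyl (S)-7-(tert-butyldiphenylsilyloxy)-6-methyl-3-oxoheptanoate, via acetoacetate dianion 6 (not isolated)
Conditions: 5, NaH, THF, 0 °C; n-BuLi, 0 °C; then 4, 0 °C → rt; 1 M HCl quench
Reagents that add atoms: none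
Why: In this acetoacetate dianion γ-alkylation (Weiler alkylation) the more basic terminal carbanion of 6 displaces the primary iodide by SN2, which forms C1–C2 and places the methine 1,5 to the future carbene carbon.

Step 5
Reactants: 7 methyl (S)-7-(tert-butyldiphenylsilyloxy)-6-methyl-3-oxoheptanoate
Product: 8 methyl (S)-7-(tert-butyldiphenylsilyloxy)-2-diazo-6-methyl-3-oxoheptanoate
Conditions: p-ABSA, Et3N, MeCN, rt
Reagents that add atoms: 4-acetamidobenzenesulfonyl azide, CC(=O)Nc1ccc(cc1)S(=O)(=O)N=[N+]=[N-]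
Why: Regitz diazo transfer to the doubly activated methylene is a mild amine-mediated reaction that affects neither the silyl ether nor the remote stereocentre.

Step 6
Reactants: 8 methyl (S)-7-(tert-butyldiphenylsilyloxy)-2-diazo-6-methyl-3-oxoheptanoate
Product: 10 methyl (1R,2S)-2-[(tert-butyldiphenylsilyloxy)methyl]-2-methyl-5-oxocyclopentane-1-carboxylate, via Rh2(OAc)4 carbenoid 9 (not isolated)
Conditions: Rh2(OAc)4 (1 mol %), CH2Cl2, reflux, slow addition of 8 at high dilution
Reagents that add atoms: none
Why: Rh2(OAc)4 takes up the diazo carbon of 8, N2 leaves, and the electrophilic carbenoid 9 attacks the C8a–H σ bond in a concerted, asynchronous three-centre transition state in which hydride character flows to C3a while C3a–C8a forms on the side from which hydrogen departs. The closest known reaction type is the intramolecular 1,5 C–H insertion of α-diazo-β-keto esters to 2-alkoxycarbonylcyclopentanones, which is established for tertiary C–H bonds and goes with retention. The one ring that closes (C3a–C3–C2–C1–C8a) does so as a 1,5-insertion through a chair-like six-centre array that counts the migrating hydrogen. C8a is controlled by the stereospecificity of the insertion, so the S centre of 8 becomes the S quaternary carbon of 10, whereas C3a is set afterwards by enolisation of the β-keto ester, which places the ester trans to CH2OTBDPS with both groups pseudo-equatorial. The step needs site selectivity for the methine over the OCH2 and C-methyl hydrogens, and the substrate secures it because the methine is the only hydrogen in a 1,5 relationship, is tertiary, and every alternative would close a six-membered ring. The TBDPS ether withdraws less electron density from the methine than an acyl group would and shields the OCH2 hydrogens and the oxygen lone pairs against insertion and ylide formation, while slow addition at high dilution holds back carbene dimerisation.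

Step 7
Reactants: 10 methyl (1R,2S)-2-[(tert-butyldiphenylsilyloxy)methyl]-2-methyl-5-oxocyclopentane-1-carboxylate
Product: 11 methyl (6R,7S)-7-[(tert-butyldiphenylsilyloxy)methyl]-7-methyl-1,4-dioxaspiro[4.4]nonane-6-carboxylate
Conditions: HOCH2CH2OH, p-TsOH·H2O (cat.), benzene, reflux, Dean–Stark
Reagents that add atoms: ethylene glycol, OCCO
Why: Acid-catalysed ketalisation with azeotropic removal of water masks the C3 ketone and removes the 1,3-dicarbonyl acidity of C3a–H, and C3a, which equilibrates through the enol of 10 during the reaction, is locked with the ester trans to CH2OTBDPS (a minor cis isomer would be separable).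

Step 8
Reactants: 11 methyl (6R,7S)-7-[(tert-butyldiphenylsilyloxy)methyl]-7-methyl-1,4-dioxaspiro[4.4]nonane-6-carboxylate
Product: 12 {(6S,7S)-7-[(tert-butyldiphenylsilyloxy)methyl]-7-methyl-1,4-dioxaspiro[4.4]nonan-6-yl}methanol
Conditions: LiAlH4, Et2O, 0 °C
Reagents that add atoms: none
Why: LiAlH4 reduces the ester to the primary C4 alcohol while ketal and silyl ether are inert to hydride, and C3a, no longer next to a carbonyl group, cannot epimerise.

Step 9
Reactants: 12 {(6S,7S)-7-[(tert-butyldiphenylsilyloxy)methyl]-7-methyl-1,4-dioxaspiro[4.4]nonan-6-yl}methanol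
Product: 13 (2S,3S)-3-[(tert-butyldiphenylsilyloxy)methyl]-2-(hydroxymethyl)-3-methylcyclopentan-1-one
Conditions: 1 M HCl, THF, rt
Reagents that add atoms: water, O
Why: Mild aqueous acid hydrolysis of the dioxolane frees the C3 ketone while the acid-stable TBDPS ether stays, and the C4 arm remains on the face of the C8a methyl, which is also its thermodynamically preferred position.

Step 10
Reactants: 13 (2S,3S)-3-[(tert-butyldiphenylsilyloxy)methyl]-2-(hydroxymethyl)-3-methylcyclopentan-1-one
Product: 14 (1R,2S,3S)-3-[(tert-butyldiphenylsilyloxy)methyl]-2-(hydroxymethyl)-3-methyl-1-(propan-2-yl)cyclopentan-1-ol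
Conditions: LaCl3·2LiCl (1.1 equiv), THF, rt; i-PrMgCl (3.5 equiv), −20 → 0 °C
Reagents that add atoms: isopropylmagnesium chloride, CC(C)[Mg]Cl
Why: In this lanthanide-assisted Grignard 1,2-addition LaCl3·2LiCl raises the carbonyl electrophilicity and lowers the basicity of i-PrMgCl so that enolisation and β-hydride reduction are held back, the first equivalent turns C4–OH into a chelating alkoxide, and the isopropyl group attacks C3 from the face opposite both the C3a arm and the pseudo-axial C8a methyl, which sets 3R with OH cis to C4.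

Step 11
Reactants: 14 (1R,2S,3S)-3-[(tert-butyldiphenylsilyloxy)methyl]-2-(hydroxymethyl)-3-methyl-1-(propan-2-yl)cyclopentan-1-ol
Product: 15 (1R,2R,5S)-5-[(tert-butyldiphenylsilyloxy)methyl]-2-hydroxy-5-methyl-2-(propan-2-yl)cyclopentane-1-carbaldehyde
Conditions: Dess–Martin periodinane, NaHCO3, CH2Cl2, 0 °C → rt
Reagents that add atoms: none
Why: Buffered Dess–Martin oxidation converts the only oxidisable (primary) alcohol into the aldehyde without dehydration or retro-aldol cleavage, and C3a keeps its configuration, which is strongly favoured here because the formyl group lies cis to OH and CH3 rather than to isopropyl and CH2OTBDPS.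

Step 12
Reactants: 15 (1R,2R,5S)-5-[(tert-butyldiphenylsilyloxy)methyl]-2-hydroxy-5-methyl-2-(propan-2-yl)cyclopentane-1-carbaldehyde
Product: 17 (1R,2S,3S)-3-[(tert-butyldiphenylsilyloxy)methyl]-2-[(1R)-1-hydroxy-3-methylbut-3-en-1-yl]-3-methyl-1-(propan-2-yl)cyclopentan-1-ol, via dialkylborinate 16 (not isolated)
Conditions: (+)-Ipc2BOMe [from (−)-α-pinene], CH2=C(CH3)CH2MgCl, Et2O, −78 °C → rt; 15, −78 °C; then NaOH, H2O2
Reagents that add atoms: methallylmagnesium chloride, CC(=C)C[Mg]Cl
Why: Brown asymmetric methallylboration runs through a closed chair (Zimmerman–Traxler) transition state in which the borane derived from (−)-α-pinene adds to the Re face of the aldehyde and sets 4R under reagent control, which should dominate because both α-branches of the aldehyde (C3 and C8a) are fully substituted and offer little bias of their own, while the hindered tertiary C3–OH is too slow to protonate the borane at −78 °C.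

Step 13
Reactants: 17 (1R,2S,3S)-3-[(tert-butyldiphenylsilyloxy)methyl]-2-[(1R)-1-hydroxy-3-methylbut-3-en-1-yl]-3-methyl-1-(propan-2-yl)cyclopentan-1-ol
Product: 18 (1R,2S,3S)-3-(hydroxymethyl)-2-[(1R)-1-hydroxy-3-methylbut-3-en-1-yl]-3-methyl-1-(propan-2-yl)cyclopentan-1-ol
Conditions: n-Bu4NF, THF, rt → 45 °C
Reagents that add atoms: none
Why: Fluoride-driven cleavage of the Si–O bond frees the C8 alcohol, and no base-sensitive group is present at this stage.

Step 14
Reactants: 18 (1R,2S,3S)-3-(hydroxymethyl)-2-[(1R)-1-hydroxy-3-methylbut-3-en-1-yl]-3-methyl-1-(propan-2-yl)cyclopentan-1-ol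
Product: 19 (1S,2S,3R)-3-hydroxy-2-[(1R)-1-hydroxy-3-methylbut-3-en-1-yl]-1-methyl-3-(propan-2-yl)cyclopentane-1-carbaldehyde
Conditions: TEMPO (cat.), PhI(OAc)2, CH2Cl2, rt
Reagents that add atoms: none
Why: Oxoammonium oxidation is sterically selective for primary over secondary alcohols, the C4 carbinol is buried between C3a and the methallyl chain, the tertiary alcohol cannot react, and the trans arrangement of the two arms prevents lactol formation and hence over-oxidation to a lactone.

Step 15
Reactants: 19 (1S,2S,3R)-3-hydroxy-2-[(1R)-1-hydroxy-3-methylbut-3-en-1-yl]-1-methyl-3-(propan-2-yl)cyclopentane-1-carbaldehyde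
Product: 20 (1R,2S,3S)-2-[(1R)-1-hydroxy-3-methylbut-3-en-1-yl]-3-(1-hydroxyprop-2-en-1-yl)-3-methyl-1-(propan-2-yl)cyclopentan-1-ol (both C8 epimers)
Conditions: CH2=CHMgBr (4 equiv), THF, −78 → 0 °C
Reagents that add atoms: vinylmagnesium bromide, C=C[Mg]Br
Why: Grignard 1,2-addition to a non-enolisable neopentyl aldehyde follows after two equivalents have deprotonated the hydroxyl groups, and the new C8 carbinol centre forms without control, which does not matter because it is erased in step 17.

Step 16
Reactants: 20 (1R,2S,3S)-2-[(1R)-1-hydroxy-3-methylbut-3-en-1-yl]-3-(1-hydroxyprop-2-en-1-yl)-3-methyl-1-(propan-2-yl)cyclopentan-1-ol (both C8 epimers)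
Product: 21 (3R,3aS,4R,8aS)-6,8a-dimethyl-3-(propan-2-yl)-1,2,3,3a,4,5,8,8a-octahydroazulene-3,4,8-triol (both C8 epimers)
Conditions: second-generation Grubbs catalyst RuCl2(=CHPh)(PCy3)(H2IMes) (5 mol %), CH2Cl2 (2 mM), reflux
Reagents that add atoms: none
Why: In the ring-closing metathesis the catalyst loads onto the monosubstituted vinyl group and closes onto the 1,1-disubstituted alkene, loss of ethylene drives formation of the seven-membered ring with its trisubstituted and necessarily Z C6=C7 bond, and no stereocentre is touched.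

Step 17
Reactants: 21 (3R,3aS,4R,8aS)-6,8a-dimethyl-3-(propan-2-yl)-1,2,3,3a,4,5,8,8a-octahydroazulene-3,4,8-triol (both C8 epimers)
Product: 22 (3R,3aS,4R,8aS)-3,4-dihydroxy-6,8a-dimethyl-3-(propan-2-yl)-2,3,3a,4,5,8a-hexahydroazulen-8(1H)-one
Conditions: activated MnO2 (excess), CH2Cl2, rt
Reagents that add atoms: none
Why: MnO2 oxidises allylic alcohols selectively, so both C8 epimers converge on the enone while the homoallylic secondary C4–OH and the tertiary C3–OH stay.

Step 18
Reactants: 23 vanillic acid
Product: 25 4-(tert-butyldimethylsilyloxy)-3-methoxybenzoic acid, via bis-silyl derivative 24 (not isolated)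
Conditions: TBSCl (2.5 equiv), imidazole, DMF, rt; then AcOH–THF–H2O, rt
Reagents that add atoms: tert-butyldimethylsilyl chloride, CC(C)(C)[Si](C)(C)Cl
Why: Exhaustive silylation followed by selective hydrolysis of the far more labile silyl ester leaves only the phenol masked, which prevents self-acylation of vanillic acid in the coupling.

Step 19
Reactants: 22 (3R,3aS,4R,8aS)-3,4-dihydroxy-6,8a-dimethyl-3-(propan-2-yl)-2,3,3a,4,5,8a-hexahydroazulen-8(1H)-one; 25 4-(tert-butyldimethylsilyloxy)-3-methoxybenzoic acid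
Product: 26 (3R,3aS,4R,8aS)-3-hydroxy-6,8a-dimethyl-8-oxo-3-(propan-2-yl)-1,2,3,3a,4,5,8,8a-octahydroazulen-4-yl 4-(tert-butyldimethylsilyloxy)-3-methoxybenzoate
Conditions: DCC, DMAP, CH2Cl2, rt
Reagents that add atoms: none
Why: Steglich esterification acylates oxygen without touching the C4–O bond so that 4R is retained, the secondary C4–OH reacts while the tertiary isopropyl-flanked C3–OH does not, and the weakly basic medium avoids vinylogous β-elimination across C4–C5.

Step 20
Reactants: 26 (3R,3aS,4R,8aS)-3-hydroxy-6,8a-dimethyl-8-oxo-3-(propan-2-yl)-1,2,3,3a,4,5,8,8a-octahydroazulen-4-yl 4-(tert-butyldimethylsilyloxy)-3-methoxybenzoate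
Product: 27 (3R,3aS,4R,8aS)-3-hydroxy-6,8a-dimethyl-8-oxo-3-(propan-2-yl)-1,2,3,3a,4,5,8,8a-octahydroazulen-4-yl 4-hydroxy-3-methoxybenzoate (CNP0136950.1)
Conditions: n-Bu4NF, AcOH (1:1), THF, 0 °C
Reagents that add atoms: none
Why: Fluoride readily cleaves the aryl silyl ether, and buffering with AcOH keeps the medium non-basic so that neither ester cleavage nor elimination of the vanillate towards a dienone should compete.

Compound list
1 | methyl (R)-3-hydroxy-2-methylpropanoate | OC[C@@H](C)C(=O)OC | starting material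
2 | methyl (R)-3-(tert-butyldiphenylsilyloxy)-2-methylpropanoate | CC(C)(C)[Si](c1ccccc1)(c1ccccc1)OC[C@@H](C)C(=O)OC | intermediate
3 | (S)-3-(tert-butyldiphenylsilyloxy)-2-methylpropan-1-ol | CC(C)(C)[Si](c1ccccc1)(c1ccccc1)OC[C@@H](C)CO | intermediate
4 | (R)-tert-butyl(3-iodo-2-methylpropoxy)diphenylsilane | CC(C)(C)[Si](c1ccccc1)(c1ccccc1)OC[C@@H](C)CI | intermediate
5 | methyl acetoacetate | COC(=O)CC(C)=O | starting material
6 | sodium lithium dianion of methyl acetoacetate (not isolated) | [Na+].[Li+].C=C([O-])C=C([O-])OC | intermediate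
7 | methyl (S)-7-(tert-butyldiphenylsilyloxy)-6-methyl-3-oxoheptanoate | CC(C)(C)[Si](c1ccccc1)(c1ccccc1)OC[C@@H](C)CCC(=O)CC(=O)OC | intermediate
8 | methyl (S)-7-(tert-butyldiphenylsilyloxy)-2-diazo-6-methyl-3-oxoheptanoate | CC(C)(C)[Si](c1ccccc1)(c1ccccc1)OC[C@@H](C)CCC(=O)C(=[N+]=[N-])C(=O)OC | intermediate
9 | Rh2(OAc)4 carbenoid of 8 (not isolated; the SMILES shows only the carbene-bearing Rh) | CC(C)(C)[Si](c1ccccc1)(c1ccccc1)OC[C@@H](C)CCC(=O)C(=[Rh])C(=O)OC | intermediate
10 | methyl (1R,2S)-2-[(tert-butyldiphenylsilyloxy)methyl]-2-methyl-5-oxocyclopentane-1-carboxylate (ester trans to CH2OTBDPS) | CC(C)(C)[Si](c1ccccc1)(c1ccccc1)OC[C@@]2(C)CCC(=O)[C@@H]2C(=O)OC | intermediate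
11 | methyl (6R,7S)-7-[(tert-butyldiphenylsilyloxy)methyl]-7-methyl-1,4-dioxaspiro[4.4]nonane-6-carboxylate | CC(C)(C)[Si](c1ccccc1)(c1ccccc1)OC[C@@]2(C)CCC3(OCCO3)[C@@H]2C(=O)OC | intermediate
12 | {(6S,7S)-7-[(tert-butyldiphenylsilyloxy)methyl]-7-methyl-1,4-dioxaspiro[4.4]nonan-6-yl}methanol | CC(C)(C)[Si](c1ccccc1)(c1ccccc1)OC[C@@]2(C)CCC3(OCCO3)[C@@H]2CO | intermediate
13 | (2S,3S)-3-[(tert-butyldiphenylsilyloxy)methyl]-2-(hydroxymethyl)-3-methylcyclopentan-1-one | CC(C)(C)[Si](c1ccccc1)(c1ccccc1)OC[C@@]2(C)CCC(=O)[C@@H]2CO | intermediate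
14 | (1R,2S,3S)-3-[(tert-butyldiphenylsilyloxy)methyl]-2-(hydroxymethyl)-3-methyl-1-(propan-2-yl)cyclopentan-1-ol | CC(C)(C)[Si](c1ccccc1)(c1ccccc1)OC[C@@]2(C)CC[C@@](O)(C(C)C)[C@@H]2CO | intermediate
15 | (1R,2R,5S)-5-[(tert-butyldiphenylsilyloxy)methyl]-2-hydroxy-5-methyl-2-(propan-2-yl)cyclopentane-1-carbaldehyde | CC(C)(C)[Si](c1ccccc1)(c1ccccc1)OC[C@@]2(C)CC[C@@](O)(C(C)C)[C@@H]2C=O | intermediate
16 | diisopinocampheylborinate of 17 at C4–O (not isolated) | CC(C)(C)[Si](c1ccccc1)(c1ccccc1)OC[C@@]2(C)CC[C@@](O)(C(C)C)[C@@H]2[C@H](OB([C@H]3C[C@H]4C[C@@H]([C@@H]3C)C4(C)C)[C@H]3C[C@H]4C[C@@H]([C@@H]3C)C4(C)C)CC(C)=C | intermediate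
17 | (1R,2S,3S)-3-[(tert-butyldiphenylsilyloxy)methyl]-2-[(1R)-1-hydroxy-3-methylbut-3-en-1-yl]-3-methyl-1-(propan-2-yl)cyclopentan-1-ol | CC(C)(C)[Si](c1ccccc1)(c1ccccc1)OC[C@@]2(C)CC[C@@](O)(C(C)C)[C@@H]2[C@H](O)CC(C)=C | intermediate
18 | (1R,2S,3S)-3-(hydroxymethyl)-2-[(1R)-1-hydroxy-3-methylbut-3-en-1-yl]-3-methyl-1-(propan-2-yl)cyclopentan-1-ol | OC[C@@]2(C)CC[C@@](O)(C(C)C)[C@@H]2[C@H](O)CC(C)=C | intermediate
19 | (1S,2S,3R)-3-hydroxy-2-[(1R)-1-hydroxy-3-methylbut-3-en-1-yl]-1-methyl-3-(propan-2-yl)cyclopentane-1-carbaldehyde | O=C[C@@]2(C)CC[C@@](O)(C(C)C)[C@@H]2[C@H](O)CC(C)=C | intermediate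
20 | (1R,2S,3S)-2-[(1R)-1-hydroxy-3-methylbut-3-en-1-yl]-3-(1-hydroxyprop-2-en-1-yl)-3-methyl-1-(propan-2-yl)cyclopentan-1-ol, both C8 epimers | C=CC(O)[C@@]2(C)CC[C@@](O)(C(C)C)[C@@H]2[C@H](O)CC(C)=C | intermediate
21 | (3R,3aS,4R,8aS)-6,8a-dimethyl-3-(propan-2-yl)-1,2,3,3a,4,5,8,8a-octahydroazulene-3,4,8-triol, both C8 epimers | O[C@@H]1CC(C)=CC(O)[C@@]2(C)CC[C@@](O)(C(C)C)[C@H]12 | intermediate
22 | (3R,3aS,4R,8aS)-3,4-dihydroxy-6,8a-dimethyl-3-(propan-2-yl)-2,3,3a,4,5,8a-hexahydroazulen-8(1H)-one | O[C@@H]1CC(C)=CC(=O)[C@@]2(C)CC[C@@](O)(C(C)C)[C@H]12 | intermediate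
23 | vanillic acid | COc1cc(C(=O)O)ccc1O | starting material
24 | tert-butyldimethylsilyl 4-(tert-butyldimethylsilyloxy)-3-methoxybenzoate (not isolated) | COc1cc(C(=O)O[Si](C)(C)C(C)(C)C)ccc1O[Si](C)(C)C(C)(C)C | intermediate
25 | 4-(tert-butyldimethylsilyloxy)-3-methoxybenzoic acid | COc1cc(C(=O)O)ccc1O[Si](C)(C)C(C)(C)C | intermediate
26 | O-TBS-protected target ester | COc1cc(C(=O)O[C@@H]2CC(C)=CC(=O)[C@@]3(C)CC[C@@](O)(C(C)C)[C@H]23)ccc1O[Si](C)(C)C(C)(C)C | intermediate
27 | CNP0136950.1, (3R,3aS,4R,8aS)-3-hydroxy-6,8a-dimethyl-8-oxo-3-(propan-2-yl)-1,2,3,3a,4,5,8,8a-octahydroazulen-4-yl 4-hydroxy-3-methoxybenzoate | COc1cc(C(=O)O[C@@H]2CC(C)=CC(=O)[C@@]3(C)CC[C@@](O)(C(C)C)[C@H]23)ccc1O | target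

Total step count: 20. Longest linear sequence: 19 (steps 1–17, 19 and 20; step 18 is a one-step side branch).

Steps most likely to fail

**1. Step 6.**
- The methine is inductively deactivated by the oxygen on the neighbouring carbon. The carbene may therefore be lost to dimerisation, to insertion next to the silyloxy oxygen, or to capture by traces of water.
- The fallback makes the same C3a–C8a bond with a free alkylidene carbene. This species is less sensitive to induction and also inserts with retention. The fallback sets out from 7.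
- Exhaustive C-methylation (MeI, K2CO3, acetone) should give methyl (S)-7-(tert-butyldiphenylsilyloxy)-2,2,6-trimethyl-3-oxoheptanoate F1.
- Krapcho demethoxycarbonylation (LiCl, wet DMSO, 150 °C) should give (S)-7-(tert-butyldiphenylsilyloxy)-2,6-dimethylheptan-3-one F2.
- Me3SiC(Li)N2 (from Me3SiCHN2 and n-BuLi, THF, −78 °C → rt) turns the ketone into the alkylidene carbene. This closes by 1,5 C–H insertion to tert-butyl{[(1S)-1-methyl-3-(propan-2-yl)cyclopent-2-en-1-yl]methoxy}diphenylsilane F3.
- A Me2AlCl-promoted carbonyl-ene reaction with paraformaldehyde bonds C4 to C3a on the face opposite CH2OTBDPS and moves the alkene to C2=C3. This should give the homoallylic alcohol with CH2OH cis to the C8a methyl, F4.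
- VO(acac)2/t-BuOOH epoxidation directed by the C4 hydroxyl should give the C2–C3 epoxide cis to CH2OH, F5.
- LiAlH4 opens the epoxide at the less substituted C2, and the sequence rejoins the route at 14.

**2. Step 10.**
- The secondary Grignard reagent may enolise or reduce the ketone.
- The β-alkoxide may suffer retro-aldol loss of formaldehyde.
- Facial selectivity or the configurational stability of C3a may be insufficient.
- The fallback sets out from 13 and removes both the alkoxide and the β-hydrogens of the nucleophile.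
- Et3SiCl/imidazole should give the C4 triethylsilyl ether of the ketone F6.
- CH2=C(CH3)MgBr with CeCl3 (THF, −78 °C) adds an sp2 carbanion from the same open face, which should give the isopropenyl carbinol F7.
- H2 over Pd/C (EtOAc) saturates the alkene to the isopropyl carbinol silyl ether F8.
- PPTS in MeOH removes the primary triethylsilyl group in the presence of TBDPS, and the sequence rejoins the route at 14.

**3. Step 12.**
- Addition to the very hindered aldehyde may be slow.
- The facial selectivity of the chiral borane may be eroded by an opposing substrate bias, or by protonolysis of the reagent at the free hydroxyl.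
- The fallback sets C4 by reduction instead of addition and sets out from 15.
- CH2=C(CH3)CH2MgCl (THF, −78 °C) should give the carbinol as a C4 epimer mixture F9.
- Dess–Martin periodinane should give the β-hydroxy ketone F10.
- Me4NBH(OAc)3 (MeCN–AcOH, −30 °C, Evans–Saksena reduction) binds to the C3 hydroxyl and delivers hydride internally. The chair transition state carries isopropyl, C8a and C5 in equatorial positions, which corresponds to 4R, and the sequence rejoins the route at 17.

Further compounds
F1 | step 6 | methyl (S)-7-(tert-butyldiphenylsilyloxy)-2,2,6-trimethyl-3-oxoheptanoate | CC(C)(C)[Si](c1ccccc1)(c1ccccc1)OC[C@@H](C)CCC(=O)C(C)(C)C(=O)OC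
F2 | step 6 | (S)-7-(tert-butyldiphenylsilyloxy)-2,6-dimethylheptan-3-one | CC(C)(C)[Si](c1ccccc1)(c1ccccc1)OC[C@@H](C)CCC(=O)C(C)C
F3 | step 6 | tert-butyl{[(1S)-1-methyl-3-(propan-2-yl)cyclopent-2-en-1-yl]methoxy}diphenylsilane | CC(C)(C)[Si](c1ccccc1)(c1ccccc1)OC[C@@]2(C)CCC(C(C)C)=C2
F4 | step 6 | {(1S,5S)-5-[(tert-butyldiphenylsilyloxy)methyl]-5-methyl-2-(propan-2-yl)cyclopent-2-en-1-yl}methanol | CC(C)(C)[Si](c1ccccc1)(c1ccccc1)OC[C@@]2(C)CC=C(C(C)C)[C@@H]2CO
F5 | step 6 | C2–C3 epoxide of F4, oxygen cis to CH2OH and to the C8a methyl | CC(C)(C)[Si](c1ccccc1)(c1ccccc1)OC[C@@]2(C)C[C@@H]3O[C@]3(C(C)C)[C@@H]2CO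
F6 | step 10 | (2S,3S)-3-[(tert-butyldiphenylsilyloxy)methyl]-3-methyl-2-[(triethylsilyloxy)methyl]cyclopentan-1-one | CC(C)(C)[Si](c1ccccc1)(c1ccccc1)OC[C@@]2(C)CCC(=O)[C@@H]2CO[Si](CC)(CC)CC
F7 | step 10 | isopropenyl carbinol from F6, OH cis to the C4 arm | CC(C)(C)[Si](c1ccccc1)(c1ccccc1)OC[C@@]2(C)CC[C@@](O)(C(C)=C)[C@@H]2CO[Si](CC)(CC)CC
F8 | step 10 | C4 triethylsilyl ether of 14 | CC(C)(C)[Si](c1ccccc1)(c1ccccc1)OC[C@@]2(C)CC[C@@](O)(C(C)C)[C@@H]2CO[Si](CC)(CC)CC
F9 | step 12 | C4 epimer mixture of 17 | CC(C)(C)[Si](c1ccccc1)(c1ccccc1)OC[C@@]2(C)CC[C@@](O)(C(C)C)[C@@H]2C(O)CC(C)=C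
F10 | step 12 | C4 ketone corresponding to 17 | CC(C)(C)[Si](c1ccccc1)(c1ccccc1)OC[C@@]2(C)CC[C@@](O)(C(C)C)[C@@H]2C(=O)CC(C)=C
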